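**Strategy.** The pyranone ring (ring C) is disconnected at C4a–C4, C4–C3 and O1–C2, which reduces the flavone to an iodoresorcinol, carbon monoxide and a ring-B arylacetylene. Two features are exploited. The one-carbon carbonyl unit C4 bridges C4a and C3 and can be delivered as CO. The oxygen substituents of ring A are related pairwise by the mirror plane through C4a and C7 (O at C5 with O1 at C8a, OMe at C6 with OMe at C8). Either hydroxyl of 2-iodo-4,5,6-trimethoxybenzene-1,3-diol can therefore become O1, and the other remains as the 5-OH. One palladium-catalysed carbonylative alkynylation–cyclisation builds ring C with ring A unprotected; ring B carries benzyl ethers that are removed last.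

Key step: step 6

Remark: Tamadone has no stereogenic centre, axis or configurable double bond, so there is no enantiomer to select; the route is planned for the single constitution shown.

**Step 1**
Reactants: 1 1,2,3-trimethoxybenzene
Product: 2 1,5-dibromo-2,3,4-trimethoxybenzene (= 4,6-dibromo-1,2,3-trimethoxybenzene)
Conditions: NBS (2.2 equiv), MeCN, rt
Reagents that add atoms: N-bromosuccinimide, O=C1CCC(=O)N1Br
Why: Electrophilic aromatic bromination: C4 and C6 are each ortho to one outer methoxy group and para to the other, whereas C5 is para only to the twisted, weakly donating central methoxy group, so two equivalents of NBS should give the 4,6-dibromide and stop there.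

**Step 2**
Reactants: 2 1,5-dibromo-2,3,4-trimethoxybenzene
Product: 4 4,5,6-trimethoxybenzene-1,3-diol, via aryl bis(diisopropyl boronate) 3 (not isolated)
Conditions: B(OiPr)3 (3 equiv), n-BuLi (2.4 equiv), THF/toluene, −78 → −20 °C; then AcOH, 30% H2O2, 0 °C → rt; Na2S2O3 quench
Reagents that add atoms: triisopropyl borate, CC(C)OB(OC(C)C)OC(C)C (boron and isopropoxy groups of 3); hydrogen peroxide, OO (hydroxyl oxygens of 4)
Why: Bromine–lithium exchange with in situ borate capture at both C–Br bonds, then peroxide oxidation of the aryl boronates (1,2-aryl shift from boron to oxygen), should replace each bromine by hydroxyl at the same carbon, the ortho-methoxy groups assisting exchange and the acidic oxidation medium limiting over-oxidation of the electron-rich diol.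

**Step 3**
Reactants: 4 4,5,6-trimethoxybenzene-1,3-diol
Product: 5 2-iodo-4,5,6-trimethoxybenzene-1,3-diol
Conditions: NIS (1.0 equiv), MeCN, −20 → 0 °C, dark, Ar; used promptly
Reagents that add atoms: N-iodosuccinimide, O=C1CCC(=O)N1I
Why: Electrophilic aromatic iodination at the only remaining ring C–H, which is ortho to both hydroxyls, should be fast with one equivalent of NIS at low temperature, and the neutral succinimide by-product avoids acid-promoted loss of iodine.

**Step 4**
Reactants: 6 2,4-dihydroxybenzaldehyde; 7 benzyl bromide
Product: 8 2,4-bis(benzyloxy)benzaldehyde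
Conditions: 7 (2.4 equiv), K2CO3, DMF, 60 °C
Reagents that add atoms: none
Why: Williamson ether synthesis; excess benzyl bromide in warm DMF should also alkylate the hydrogen-bonded 2-hydroxyl, and the aldehyde is inert to carbonate.

**Step 5**
Reactants: 8 2,4-bis(benzyloxy)benzaldehyde
Product: 9 2,4-bis(benzyloxy)-1-ethynylbenzene
Conditions: dimethyl (1-diazo-2-oxopropyl)phosphonate, K2CO3, MeOH/THF, 0 °C → rt
Reagents that add atoms: dimethyl (1-diazo-2-oxopropyl)phosphonate, CC(=O)C(=[N+]=[N-])P(=O)(OC)OC (terminal alkyne carbon)
Why: Ohira–Bestmann (Seyferth–Gilbert) homologation of a non-enolisable aryl aldehyde under carbonate/methanol, to which benzyl ethers are inert, should give the terminal alkyne via the diazoalkene and a 1,2-hydride shift.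

**Step 6**
Reactants: 5 2-iodo-4,5,6-trimethoxybenzene-1,3-diol; 9 2,4-bis(benzyloxy)-1-ethynylbenzene (1.2 equiv); 10 carbon monoxide
Product: 13 2-[2,4-bis(benzyloxy)phenyl]-5-hydroxy-6,7,8-trimethoxy-4H-chromen-4-one, via ortho-hydroxyaryl ynone 11 (not isolated), via diethylamino enaminone 12 (not isolated)
Conditions: PdCl2(dppf) (5 mol %), CO (20 bar), degassed Et2NH (solvent), 120 °C, autoclave, copper-free
Reagents that add atoms: diethylamine, CCNCC (its atoms are carried only by intermediate 12 and leave again on ring closure)
Why: Pd(0) inserts into the C–I bond of 5, CO insertion gives an aroylpalladium(II) intermediate, and amine-assisted alkynylation with 9 followed by reductive elimination forms C4a–C4 and C4–C3 in ynone 11. Diethylamine adds to the ynone β-carbon to give enaminone 12, and one of the two ortho-hydroxyls then attacks that same carbon and expels the amine, forming O1–C2 and closing ring C by a 6-endo addition–elimination. The closest known reaction type is the palladium-catalysed carbonylative Sonogashira annulation of ortho-iodophenols with terminal alkynes to flavones. No stereocentre is formed. The step needs six-membered closure to the flavone instead of 5-exo closure to an aurone, which the enaminone secures because its β-carbon is the only electrophilic alkene carbon; it also needs carbonylative in preference to direct alkynylation, which CO pressure and the absence of copper favour. Regiochemistry on ring A is not an issue: the hydroxyls of 5 are symmetry-related, so both modes of closure lead to 13 and the spectator hydroxyl ends up as the chelated 5-OH without any masking.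

**Step 7**
Reactants: 13 2-[2,4-bis(benzyloxy)phenyl]-5-hydroxy-6,7,8-trimethoxy-4H-chromen-4-one
Product: 14 Tamadone, 2-(2,4-dihydroxyphenyl)-5-hydroxy-6,7,8-trimethoxy-4H-chromen-4-one
Conditions: H2 (1 atm), 10% Pd/C, EtOAc/MeOH, rt, stopped at full conversion
Reagents that add atoms: none
Why: Catalytic hydrogenolysis of benzyl aryl ethers on Pd/C at ambient pressure should free both ring-B hydroxyls, while the methyl ethers and the conjugated chromone C2=C3 bond, which is reduced much more slowly, should survive.

**Compound list**
1 | 1,2,3-trimethoxybenzene | COc1cccc(OC)c1OC | starting material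
2 | 1,5-dibromo-2,3,4-trimethoxybenzene | COc1c(Br)cc(Br)c(OC)c1OC | intermediate
3 | tetraisopropyl (4,5,6-trimethoxy-1,3-phenylene)diboronate (present as its lithium borate complex until acidified) | COc1c(B(OC(C)C)OC(C)C)cc(B(OC(C)C)OC(C)C)c(OC)c1OC | intermediate
4 | 4,5,6-trimethoxybenzene-1,3-diol | COc1c(O)cc(O)c(OC)c1OC | intermediate
5 | 2-iodo-4,5,6-trimethoxybenzene-1,3-diol | COc1c(O)c(I)c(O)c(OC)c1OC | intermediate
6 | 2,4-dihydroxybenzaldehyde | O=Cc1ccc(O)cc1O | starting material
7 | benzyl bromide | BrCc1ccccc1 | starting material
8 | 2,4-bis(benzyloxy)benzaldehyde | O=Cc1ccc(OCc2ccccc2)cc1OCc1ccccc1 | intermediate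
9 | 2,4-bis(benzyloxy)-1-ethynylbenzene | C#Cc1ccc(OCc2ccccc2)cc1OCc1ccccc1 | intermediate
10 | carbon monoxide | [C-]#[O+] | starting material
11 | 3-[2,4-bis(benzyloxy)phenyl]-1-(2,6-dihydroxy-3,4,5-trimethoxyphenyl)prop-2-yn-1-one | COc1c(O)c(C(=O)C#Cc2ccc(OCc3ccccc3)cc2OCc2ccccc2)c(O)c(OC)c1OC | intermediate
12 | (E)-3-[2,4-bis(benzyloxy)phenyl]-3-(diethylamino)-1-(2,6-dihydroxy-3,4,5-trimethoxyphenyl)prop-2-en-1-one | COc1c(O)c(C(=O)/C=C(/N(CC)CC)c2ccc(OCc3ccccc3)cc2OCc2ccccc2)c(O)c(OC)c1OC | intermediate
13 | 2-[2,4-bis(benzyloxy)phenyl]-5-hydroxy-6,7,8-trimethoxy-4H-chromen-4-one | COc1c(OC)c(O)c2c(=O)cc(-c3ccc(OCc4ccccc4)cc3OCc3ccccc3)oc2c1OC | intermediate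
14 | Tamadone, 2-(2,4-dihydroxyphenyl)-5-hydroxy-6,7,8-trimethoxy-4H-chromen-4-one | COc1c(OC)c(O)c2c(=O)cc(-c3ccc(O)cc3O)oc2c1OC | target

**Step count.** Total: 7 steps. Longest linear sequence: 5 steps (1, 2, 3, 6, 7); the alkyne branch (4, 5) joins at step 6.

**Steps most likely to fail**

Step 6. On this very electron-rich, doubly ortho-substituted iodide, the carbonylative coupling may be outrun by direct CO-free alkynylation with closure to a benzofuran, by aminocarbonylation of the aroylpalladium by the amine solvent, or by reductive loss of iodine. The fallback is the classical chalcone route. It sets out from diol 4 and aldehyde 8 and comes back at 13. Friedel–Crafts C-acetylation of 4 at its only ring C–H (Ac2O, BF3·OEt2, 60 °C) should give 1-(2,6-dihydroxy-3,4,5-trimethoxyphenyl)ethan-1-one F1. Claisen–Schmidt condensation of F1 with 8 (KOH, EtOH, rt) should give (E)-3-[2,4-bis(benzyloxy)phenyl]-1-(2,6-dihydroxy-3,4,5-trimethoxyphenyl)prop-2-en-1-one F2. Iodine-catalysed oxidative cyclisation of F2 in DMSO at 120 °C should form O1–C2 and dehydrogenate to 13; the ring-A symmetry again makes the choice of hydroxyl irrelevant.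

Step 2. The second bromine–lithium exchange may be incomplete, or an aryllithium may be protonated, leaving one position unoxidised; the peroxide may also over-oxidise the electron-rich diol. The fallback replaces organolithium chemistry by palladium catalysis. It sets out from 2 and comes back at 4. Double Miyaura borylation (B2pin2, PdCl2(dppf), KOAc, dioxane, 90 °C) should give 2,2'-(4,5,6-trimethoxy-1,3-phenylene)bis(4,4,5,5-tetramethyl-1,3,2-dioxaborolane) F3, an isolable and purifiable solid. Mild oxidation of F3 (30% H2O2, aq. NaHCO3, THF, 0 °C → rt) should then give 4.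

Step 3. Single-electron oxidation of the pentaoxygenated ring to quinonoid material may compete with C-iodination, and the iodination may reverse (protodeiodination) during work-up. The fallback introduces iodine through a carbanion instead of an electrophilic substitution on the free diol. It sets out from 4 and comes back at 5. Bis-protection (MOMCl, i-Pr2NEt, CH2Cl2, 0 °C → rt) should give 1,2,3-trimethoxy-4,6-bis(methoxymethoxy)benzene F4. Directed ortho-lithiation of F4 between the two MOM ethers (n-BuLi, THF, 0 °C) and an iodine quench should give 2-iodo-4,5,6-trimethoxy-1,3-bis(methoxymethoxy)benzene F5. Brief acetal cleavage of F5 (cat. HCl, MeOH, rt) should return 5.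

**Further compounds**
F1 | step 6 | 1-(2,6-dihydroxy-3,4,5-trimethoxyphenyl)ethan-1-one | COc1c(O)c(C(C)=O)c(O)c(OC)c1OC
F2 | step 6 | (E)-3-[2,4-bis(benzyloxy)phenyl]-1-(2,6-dihydroxy-3,4,5-trimethoxyphenyl)prop-2-en-1-one | COc1c(O)c(C(=O)/C=C/c2ccc(OCc3ccccc3)cc2OCc2ccccc2)c(O)c(OC)c1OC
F3 | step 2 | 2,2'-(4,5,6-trimethoxy-1,3-phenylene)bis(4,4,5,5-tetramethyl-1,3,2-dioxaborolane) | COc1c(B2OC(C)(C)C(C)(C)O2)cc(B2OC(C)(C)C(C)(C)O2)c(OC)c1OC
F4 | step 3 | 1,2,3-trimethoxy-4,6-bis(methoxymethoxy)benzene | COCOc1cc(OCOC)c(OC)c(OC)c1OC
F5 | step 3 | 2-iodo-4,5,6-trimethoxy-1,3-bis(methoxymethoxy)benzene | COCOc1c(I)c(OCOC)c(OC)c(OC)c1OC
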